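**Retrosynthetic overview**

1. Target 22 ← saponification of methyl ester 21 ← Sonogashira coupling of ring alkyne 17 with the (E)-iododiene 20 (from dec-9-en-1-ol by oxidation and Takai olefination).
2. 17 ← resolved cis-ketal acetate 14 (acetate methanolysis, oxidation, Ohira–Bestmann homologation); 14 ← racemic 13 by chromatography on a chiral phase.
3. The strategy rests on the only ring, the 1,2-dioxane O1–O2–C3–C4–C5–C6: the peroxyketal carbon C6 and its neighbour C5 are a ketone carbon and its alpha-carbon, C4–C3 (C3 carrying the CH2CO2H arm) is a terminal alkene, and O1–O2 is dioxygen.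
4. So 13 ← peroxyhemiketal 12 (acidic methanol) ← 10 (loss of a temporary CO2tBu group on C5) ← trivalent-manganese-catalysed aerobic annulation of beta-keto ester 6, methyl but-3-enoate 7 and O2 8, which closes the ring in one step.
5. 6 ← delta-valerolactone 1 and Meldrum's acid 4 in three steps.

Key step: step 4

Remark: C3 is formed as a racemate in the ring-forming step, so the single (3S,6R) enantiomer (OMe cis to the C3 acetic acid arm, as read from the target SMILES) is taken from a chromatographic resolution of ketal 13.

**Route**

Step 1
Reactants: 1 delta-valerolactone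
Product: 3 5-acetoxypentanoic acid, via sodium 5-hydroxypentanoate 2 (not isolated)
Conditions: NaOH, H2O, 60 °C; evaporate; Ac2O, pyridine, rt; then H2O, 1 M HCl (pH 2)
Reagents that add atoms: sodium hydroxide [Na+].[OH-]; acetic anhydride CC(=O)OC(C)=O
Why: Lactone saponification gives the sodium hydroxy carboxylate, which cannot relactonise, and O-acetylation of the primary alcohol followed by acidic work-up (which also hydrolyses any mixed anhydride) should give the acetoxy acid (ester hydrolysis, then esterification).

Step 2
Reactants: 3 5-acetoxypentanoic acid; 4 Meldrum's acid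
Product: 5 5-(5-acetoxy-1-hydroxypentylidene)-2,2-dimethyl-1,3-dioxane-4,6-dione (acyl Meldrum's acid, enol form)
Conditions: DCC, DMAP, CH2Cl2, 0 °C→rt; KHSO4 wash
Reagents that add atoms: none
Why: Carbodiimide activation of the acid and DMAP-mediated C-acylation of the Meldrum's acid enolate is the standard entry to 5-acyl Meldrum's acids, and the acetate is inert.

Step 3
Reactants: 5 acyl Meldrum's acid
Product: 6 tert-butyl 7-acetoxy-3-oxoheptanoate
Conditions: t-BuOH (excess), toluene, 90 °C
Reagents that add atoms: tert-butanol CC(C)(C)O
Why: Thermolysis of the acyl Meldrum's acid releases acetone and CO2 to give an acylketene that is trapped by tert-butanol (Meldrum's acid route to beta-keto esters).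

Step 4
Reactants: 6 tert-butyl 7-acetoxy-3-oxoheptanoate; 7 methyl but-3-enoate; 8 dioxygen
Product: 10 tert-butyl 3-(4-acetoxybutyl)-3-hydroxy-6-(2-methoxy-2-oxoethyl)-1,2-dioxane-4-carboxylate (racemic diastereomer mixture), via open-chain hydroperoxide 9 (not isolated)
Conditions: Mn(OAc)3·2H2O (10 mol %), 7 (5 equiv), AcOH, dry air (1 atm), 23 °C
Reagents that add atoms: none
Why: Trivalent manganese oxidises the enol of 6 to an electrophilic radical at the future C5, which adds to the unsubstituted terminus of 7 (future C4); the secondary radical at the future C3 captures O2, and reduction of the peroxyl radical by divalent manganese regenerates the oxidant and gives hydroperoxide 9. The hydroperoxide oxygen then adds to the ketone carbonyl (future C6) in a 6-exo-trig closure, so C4–C5, O2–C3 and O1–C6 and the 1,2-dioxan-3-ol ring are formed in one operation. The closest known reaction type is the manganese-triacetate-mediated aerobic [2+2+2] peroxidation of 1,3-dicarbonyl compounds with alkenes. C3 is formed without control (racemic), and the configurations at C5 and C6 do not matter because they are erased or reset later (decarboxylation, equilibrating ketalisation). The step needs radical attack at the terminal alkene carbon, which the monosubstituted alkene secures, and it needs the intermolecular addition to win over intramolecular radical capture and direct oxygenation of the keto ester, which the saturated acetoxybutyl chain and the excess of cheap alkene under air (not pure O2) are meant to secure.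

Step 5
Reactants: 10 tert-butyl dioxanol carboxylate
Product: 12 methyl 2-[6-(4-acetoxybutyl)-6-hydroxy-1,2-dioxan-3-yl]acetate (racemic anomer mixture), via dioxanol carboxylic acid 11 (not isolated)
Conditions: TFA/CH2Cl2 (1:4), H2O (2 equiv), 0 °C→rt; evaporate; toluene, 50 °C
Reagents that add atoms: none
Why: Acidolysis of the tert-butyl ester (loss of isobutene) gives acid 11, whose ring-opened gamma-hydroperoxy beta-keto acid tautomer should decarboxylate through the usual six-membered transition state on gentle warming and then reclose to the peroxyhemiketal; the methyl ester and acetate resist TFA and the added water is meant to suppress dehydration of the hemiketal.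

Step 6
Reactants: 12 dioxanol
Product: 13 rac-methyl 2-[(3S*,6R*)-6-(4-acetoxybutyl)-6-methoxy-1,2-dioxan-3-yl]acetate (racemic cis ketal)
Conditions: TsOH·H2O (5 mol %), MeOH, 0 °C→rt; chromatography
Reagents that add atoms: methanol CO
Why: Acid-catalysed exchange of the hemiketal OH for OMe through the peroxycarbenium ion is reversible, so the thermodynamic isomer with axial OMe (anomeric effect) and both carbon substituents equatorial, i.e. OMe cis to the C3 arm, should predominate, and the minor trans isomer would be separated and re-equilibrated (peroxyketal formation).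

Step 7
Reactants: 13 racemic cis ketal
Product: 14 methyl 2-[(3S,6R)-6-(4-acetoxybutyl)-6-methoxy-1,2-dioxan-3-yl]acetate
Conditions: preparative HPLC, amylose tris(3,5-dimethylphenylcarbamate) phase, hexane/i-PrOH, rt
Reagents that add atoms: none
Why: Resolution of a racemate by chromatography on a chiral stationary phase changes no bond, and the required (3S,6R) enantiomer would be identified by anomalous-dispersion X-ray analysis of a crystalline heavy-atom derivative or by vibrational circular dichroism before it is carried on.

Step 8
Reactants: 14 resolved ketal acetate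
Product: 15 methyl 2-[(3S,6R)-6-(4-hydroxybutyl)-6-methoxy-1,2-dioxan-3-yl]acetate
Conditions: K2CO3 (0.2 equiv), MeOH, 0 °C
Reagents that add atoms: none
Why: Catalytic carbonate in methanol transesterifies the primary acetate (Zemplén-type methanolysis), while exchange at the methyl ester is degenerate and the peroxyketal, which has no hydrogen on C6, should be stable to mild base at 0 °C.

Step 9
Reactants: 15 alcohol
Product: 16 methyl 2-[(3S,6R)-6-methoxy-6-(4-oxobutyl)-1,2-dioxan-3-yl]acetate
Conditions: Dess–Martin periodinane, pyridine, CH2Cl2, 0 °C→rt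
Reagents that add atoms: none
Why: Dess–Martin oxidation stops at the aldehyde under buffered, non-reducing conditions that should leave the O–O bond and the acid-sensitive ketal intact.

Step 10
Reactants: 16 aldehyde
Product: 17 methyl 2-[(3S,6R)-6-methoxy-6-(pent-4-yn-1-yl)-1,2-dioxan-3-yl]acetate
Conditions: dimethyl (1-diazo-2-oxopropyl)phosphonate, K2CO3, MeOH, 0 °C→rt
Reagents that add atoms: Ohira–Bestmann reagent CC(=O)C(=[N+]=[N-])P(=O)(OC)OC
Why: In the Ohira–Bestmann variant of the Seyferth–Gilbert homologation, methanolysis of the reagent gives the diazomethylphosphonate anion, which converts the aldehyde into the terminal alkyne through an alkylidene carbene 1,2-shift under mild carbonate conditions that the ester and peroxide should tolerate.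

Step 11
Reactants: 18 dec-9-en-1-ol
Product: 19 dec-9-enal
Conditions: Dess–Martin periodinane, CH2Cl2, 0 °C→rt
Reagents that add atoms: none
Why: Dess–Martin oxidation of a primary alcohol gives the aldehyde without touching the terminal alkene.

Step 12
Reactants: 19 dec-9-enal
Product: 20 (E)-1-iodoundeca-1,10-diene
Conditions: CrCl2, CHI3, dioxane/THF (6:1), 0 °C→rt
Reagents that add atoms: iodoform IC(I)I
Why: In the Takai olefination the geminal dichromium species from CHI3 and divalent chromium adds to the aldehyde and eliminates to give the (E)-vinyl iodide, dioxane as cosolvent raising the E preference, and the remote alkene is inert.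

Step 13
Reactants: 17 ring alkyne; 20 (E)-1-iodoundeca-1,10-diene
Product: 21 methyl 2-[(3S,6R)-6-[(6E)-hexadeca-6,15-dien-4-yn-1-yl]-6-methoxy-1,2-dioxan-3-yl]acetate
Conditions: PdCl2(PPh3)2 (3 mol %), CuI (6 mol %), Et3N, THF, rt
Reagents that add atoms: none
Why: Sonogashira coupling of a terminal alkyne with a vinyl iodide runs at room temperature with retention of the E geometry; dialkyl peroxyketals without an O–H are known to tolerate zerovalent palladium, CuI and amine, and the unactivated terminal alkene does not react.

Step 14
Reactants: 21 enyne methyl ester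
Product: 22 2-[(3S,6R)-6-[(6E)-hexadeca-6,15-dien-4-yn-1-yl]-6-methoxy-1,2-dioxan-3-yl]acetic acid (target)
Conditions: LiOH, THF/H2O (3:1), 0 °C→rt; then 0.5 M HCl to pH 4, 0 °C
Reagents that add atoms: lithium hydroxide [Li+].[OH-]
Why: Saponification of the methyl ester at low temperature followed by brief cold acidification should free the acid, since C6 carries no hydrogen and the C3 hydrogen is not activated enough for Kornblum–DeLaMare cleavage under these conditions, so both stereocentres should be retained.

**Compound list**

1 | delta-valerolactone | O=C1CCCCO1 | starting material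
2 | sodium 5-hydroxypentanoate | [Na+].[O-]C(=O)CCCCO | intermediate
3 | 5-acetoxypentanoic acid | CC(=O)OCCCCC(=O)O | intermediate
4 | Meldrum's acid | CC1(C)OC(=O)CC(=O)O1 | starting material
5 | 5-(5-acetoxy-1-hydroxypentylidene)-2,2-dimethyl-1,3-dioxane-4,6-dione | CC(=O)OCCCCC(O)=C1C(=O)OC(C)(C)OC1=O | intermediate
6 | tert-butyl 7-acetoxy-3-oxoheptanoate | CC(=O)OCCCCC(=O)CC(=O)OC(C)(C)C | intermediate
7 | methyl but-3-enoate | C=CCC(=O)OC | starting material
8 | dioxygen | O=O | starting material
9 | 1-tert-butyl 6-methyl 2-(5-acetoxypentanoyl)-4-hydroperoxyhexanedioate (racemic diastereomer mixture) | CC(=O)OCCCCC(=O)C(CC(OO)CC(=O)OC)C(=O)OC(C)(C)C | intermediate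
10 | tert-butyl 3-(4-acetoxybutyl)-3-hydroxy-6-(2-methoxy-2-oxoethyl)-1,2-dioxane-4-carboxylate (racemic diastereomer mixture) | CC(=O)OCCCCC1(O)OOC(CC(=O)OC)CC1C(=O)OC(C)(C)C | intermediate
11 | 3-(4-acetoxybutyl)-3-hydroxy-6-(2-methoxy-2-oxoethyl)-1,2-dioxane-4-carboxylic acid (racemic diastereomer mixture) | CC(=O)OCCCCC1(O)OOC(CC(=O)OC)CC1C(=O)O | intermediate
12 | methyl 2-[6-(4-acetoxybutyl)-6-hydroxy-1,2-dioxan-3-yl]acetate (racemic anomer mixture) | CC(=O)OCCCCC1(O)CCC(CC(=O)OC)OO1 | intermediate
13 | rac-methyl 2-[(3S*,6R*)-6-(4-acetoxybutyl)-6-methoxy-1,2-dioxan-3-yl]acetate (racemate; relative configuration drawn) | CC(=O)OCCCC[C@]1(OC)CC[C@@H](CC(=O)OC)OO1 | intermediate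
14 | methyl 2-[(3S,6R)-6-(4-acetoxybutyl)-6-methoxy-1,2-dioxan-3-yl]acetate (single enantiomer) | CC(=O)OCCCC[C@]1(OC)CC[C@@H](CC(=O)OC)OO1 | intermediate
15 | methyl 2-[(3S,6R)-6-(4-hydroxybutyl)-6-methoxy-1,2-dioxan-3-yl]acetate | OCCCC[C@]1(OC)CC[C@@H](CC(=O)OC)OO1 | intermediate
16 | methyl 2-[(3S,6R)-6-methoxy-6-(4-oxobutyl)-1,2-dioxan-3-yl]acetate | O=CCCC[C@]1(OC)CC[C@@H](CC(=O)OC)OO1 | intermediate
17 | methyl 2-[(3S,6R)-6-methoxy-6-(pent-4-yn-1-yl)-1,2-dioxan-3-yl]acetate | C#CCCC[C@]1(OC)CC[C@@H](CC(=O)OC)OO1 | intermediate
18 | dec-9-en-1-ol | C=CCCCCCCCCO | starting material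
19 | dec-9-enal | C=CCCCCCCCC=O | intermediate
20 | (E)-1-iodoundeca-1,10-diene | C=CCCCCCCC/C=C/I | intermediate
21 | methyl 2-[(3S,6R)-6-[(6E)-hexadeca-6,15-dien-4-yn-1-yl]-6-methoxy-1,2-dioxan-3-yl]acetate | C=CCCCCCCC/C=C/C#CCCC[C@]1(OC)CC[C@@H](CC(=O)OC)OO1 | intermediate
22 | 2-[(3S,6R)-6-[(6E)-hexadeca-6,15-dien-4-yn-1-yl]-6-methoxy-1,2-dioxan-3-yl]acetic acid | C=CCCCCCCC/C=C/C#CCCC[C@]1(OC)CC[C@@H](CC(=O)O)OO1 | target

**Step count**

Total steps: 14. Longest linear sequence: 12 steps (steps 1–10, 13 and 14); steps 11–12 make the iododiene.

**Steps most likely to fail**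

Step 4. Radical addition to the monosubstituted, unactivated alkene may be too slow, so that direct oxygenation of the keto ester radical and allylic autoxidation of the butenoate take over and little ring product forms. The fallback installs the peroxide after the carbon chain is complete and sets out from 6. C-Alkylation with methyl (E)-4-bromobut-2-enoate (K2CO3, acetone) would give 6-tert-butyl 1-methyl (2E)-5-(5-acetoxypentanoyl)hex-2-enedioate F1. TFA and then warming in toluene would give methyl (2E)-10-acetoxy-6-oxodec-2-enoate F2. Takai–Lombardo methylenation of the ketone (Zn, CH2Br2, TiCl4) would give methyl (2E)-10-acetoxy-6-methylidenedec-2-enoate F3. Ozonolysis of the electron-rich 1,1-disubstituted alkene in MeOH/CH2Cl2 at −78 °C would give methyl (2E)-10-acetoxy-6-hydroperoxy-6-methoxydec-2-enoate F4. Et2NH in CF3CH2OH would then close the ring by intramolecular conjugate addition of the hydroperoxide to the enoate; after removal of the trans isomer this comes back to the route at 13.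

Step 5. Acid may dehydrate the peroxyhemiketal or break the O–O bond (Criegee- or Hock-type fragmentation) during ester acidolysis, or the decarboxylation may stall because the ring-closed form opens too slowly. The fallback replaces acidolysis by fluoride-triggered ester fragmentation and sets out from 5. Thermolysis in toluene with 2-(trimethylsilyl)ethanol would give 2-(trimethylsilyl)ethyl 7-acetoxy-3-oxoheptanoate F5. The same Mn(OAc)3-catalysed aerobic annulation with 7 and 8 would give 2-(trimethylsilyl)ethyl 3-(4-acetoxybutyl)-3-hydroxy-6-(2-methoxy-2-oxoethyl)-1,2-dioxane-4-carboxylate F6. Bu4NF buffered with AcOH (THF, 0 °C→rt) would release acid 11 under near-neutral conditions, and gentle warming would give 12, where the route is rejoined.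

Step 12. The E preference of the chromium-mediated olefination may erode, and the Z iodide, which cannot readily be separated, would then be carried through the coupling. The fallback sets the geometry by syn hydrometalation and sets out from 19. Ohira–Bestmann homologation (K2CO3, MeOH) would give undec-1-en-10-yne F7. Hydrozirconation of the terminal alkyne with Cp2Zr(H)Cl (1 equiv, THF, rt; the alkyne reacts faster than the terminal alkene) followed by I2 would give 20 as the E isomer only.

**Further compounds**

F1 | step 4 | 6-tert-butyl 1-methyl (2E)-5-(5-acetoxypentanoyl)hex-2-enedioate | CC(=O)OCCCCC(=O)C(C/C=C/C(=O)OC)C(=O)OC(C)(C)C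
F2 | step 4 | methyl (2E)-10-acetoxy-6-oxodec-2-enoate | CC(=O)OCCCCC(=O)CC/C=C/C(=O)OC
F3 | step 4 | methyl (2E)-10-acetoxy-6-methylidenedec-2-enoate | CC(=O)OCCCCC(=C)CC/C=C/C(=O)OC
F4 | step 4 | methyl (2E)-10-acetoxy-6-hydroperoxy-6-methoxydec-2-enoate (racemic) | CC(=O)OCCCCC(OC)(OO)CC/C=C/C(=O)OC
F5 | step 5 | 2-(trimethylsilyl)ethyl 7-acetoxy-3-oxoheptanoate | CC(=O)OCCCCC(=O)CC(=O)OCC[Si](C)(C)C
F6 | step 5 | 2-(trimethylsilyl)ethyl 3-(4-acetoxybutyl)-3-hydroxy-6-(2-methoxy-2-oxoethyl)-1,2-dioxane-4-carboxylate (racemic diastereomer mixture) | CC(=O)OCCCCC1(O)OOC(CC(=O)OC)CC1C(=O)OCC[Si](C)(C)C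
F7 | step 12 | undec-1-en-10-yne | C=CCCCCCCCC#C
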